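# Total synthesis proposal for CNP0482898.0 (meta-depside 12)

Atom labels used throughout:
- **Ring A** is C1–C6. C1 bears the acyl carbon C7, C2 bears OMe, C4 bears OH and C6 bears propyl.
- **Ring B** is C1'–C6'. C1' bears CO2H, C2' OH, C3' the ester oxygen O3', C4' OH, C5' H and C6' propyl.

## The problem

The target 12 is a meta-depside in which two units of one C10 monomer, divaric acid (2,4-dihydroxy-6-propylbenzoic acid), are joined by a single ester from C7 of ring A to an oxygen on C3' of ring B. Ring B is therefore pentasubstituted and carries three contiguous oxygens. The acyl group must sit on the central, most crowded oxygen (O3'), while both neighbours stay free phenols between which an acyl group can wander. The ester unites a di-ortho-substituted benzoic acid with a di-ortho-substituted phenol, which is the worst case for acyl transfer. In ring A the methyl group is on O2, the chelated and less reactive oxygen, and O4 is free, which reverses the innate order of alkylation. There is no stereocentre and no stable axis, so only position has to be controlled: O2 against O4, C3' against C5', and O3' against O2' and O4'. The aryl ester is cleaved by hydroxide, alkoxides and amines, the salicylic acid of ring B loses CO2 on heating or in acid, and the C2 methyl ether next to C7 falls to chelating Lewis acids, so the last step must be neutral. The enabling feature is that C3' lies between O2' and O4' and meta to the C1' carboxyl, which makes it the most nucleophilic carbon of ring B, and removing the aroyloxy group from it leaves the plain divarate monomer with a C3'–H bond; the depside oxygen can therefore arrive together with ring A if a carboxyl oxygen of ring A is made electrophilic.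

## Retrosynthesis

**12 ⇒ 11.** The two O–CH2Ph bonds are cut, one on the C1' carboxyl and one on O4 of ring A. Benzyl is the only group on both sites that leaves under neutral, non-nucleophilic conditions. Base, acid and Lewis acid would each attack the depside ester, the salicylic acid or the C2 methyl ether. The forward reaction only has to be one hydrogenolysis that touches nothing else.

**11 ⇒ 2 + 8 (key cut).**
- The aryl–oxygen bond C3'–O3' is cut, not its neighbour, the acyl bond C7–O3'.
- The acyl cut leaves a 2,3,4-trioxygenated ring B. Its third oxygen must first be installed, and its three phenols must then be told apart.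
- The aryl cut removes that oxygen altogether and returns benzyl divarate 2, a compound with only C3'–H at the site.
- The other fragment is the ring-A carboxylate oxygen in reversed polarity, that is, the diaroyl peroxide 8.
- Both partners are one-ring divarate derivatives, and 8 is only acid 5 in activated form.
- The forward reaction must join two nucleophilic atoms, a carboxyl oxygen and C3'. It must choose C3' over C5' and attack the O–O bond rather than the carbonyl group.
- One operation then installs O3', forms the depside link on the central oxygen and avoids the hindered acyl transfer.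

**8 ⇒ 6 + 7.** One acyl–oxygen bond (C7–OO) of the peroxide is cut. This gives acid chloride 6 and peroxy acid 7, the same aroyl group in two states of activation. A symmetrical peroxide leaves no doubt about which aroyloxy group is transferred, which a mixed peroxide would. The half that is not transferred comes back as 5. The forward reaction is the acylation of a peroxy acid by an acid chloride, and each half enters as a reactant of its own.

**7 ⇒ 6 ⇒ 5.** The C7–OOH bond is cut to 6 and hydrogen peroxide, so the O–O bond is bought ready-made. The C7–Cl bond is then cut to acid 5. One batch of 6 is divided: one portion is perhydrolysed to 7 and the other is kept to acylate it. Both forward reactions are standard acyl substitutions with small nucleophiles.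

**5 ⇒ 4 ⇒ 3 ⇒ 2.** The cuts are the ester O–benzyl (4), O2–CH3 (3) and O4–CH2Ph (2). The order follows the chelation of O2–H to the ester carbonyl. The free O4–H is capped first with the group that the end game removes, and only then is the reluctant O2–H methylated. This sets the "reversed" pattern of ring A without any selective deprotection. The precursor is again 2, so both rings branch from one intermediate.

**2 ⇒ 1.** The benzyl ester is cut, which leads to commercial divaric acid 1. The whole carbon skeleton of 12 comes from this single monomer. The forward reaction must alkylate the carboxylate and leave both phenols alone.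

## Roads not taken

**Alternative 1 (the most obvious):**
- *Cut:* the acyl bond C7–O3'.
- *Forward key step:* esterification (DCC or TFAA) of 5 with benzyl 2,4-bis(benzyloxy)-3-hydroxy-6-propylbenzoate A1 to give the fully benzylated depside A2, followed by hydrogenolysis.
- *Why not:* A1 costs four steps from 2 (C3' formylation, double O-benzylation, Baeyer–Villiger oxidation and formate cleavage), all spent on installing and exposing one oxygen. The coupling then forces a di-ortho-substituted acyl donor onto a phenol flanked by two benzyloxy groups. The chosen plan needs no oxygen differentiation on ring B, and it turns the hindrance at C7 into an advantage.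

**Alternative 2 (biomimetic):**
- *Cut:* the acyl bond C7–O4' of the para-depside A3 in place of C7–O3', so that O3' is added to the assembled dimer.
- *Forward key steps:* esterify O4' of 2 with 5 to give the para-depside A3, hydroxylate C3' to give the 3'-hydroxy para-depside A4, and let the acyl group shift from O4' to O3'.
- *Why not:* the shift is credible, because O4' is the vinylogous-acid oxygen and the best leaving group. The hydroxylation has no chemical counterpart. After acylation ring B is a deactivated, chelated salicylate, and ring A is the more electron-rich ring, so electrophilic oxidants would attack the wrong ring or C5'. The chosen plan oxidises ring B while it is still a free resorcinol and keeps the thermodynamic bias toward O3' as a safeguard.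

**Alternative 3:**
- *Cut:* excise O3' from C7–O3'–C3', leaving the C7–C3' bond of a benzophenone.
- *Forward key steps:* Friedel–Crafts acylation of 2, or Fries shift of the para-depside A3, to give the tetra-ortho-substituted benzophenone A5, followed by Baeyer–Villiger oxidation.
- *Why not:* the C–C bond uses natural polarity, but peracid addition to so crowded a ketone is slow. The two electron-rich aryl groups have nearly equal migratory aptitude, so oxygen insertion on the wrong side of the carbonyl group is as likely as on the right side. Dakin conditions, which would favour the hydroxyaryl ring, are basic peroxide and would cleave the product ester.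

Key step: step 8

Assumption: the SMILES contains no stereocentre, no stereodefined double bond and no hindered axis, so 12 is achiral and the request for a single enantiomer is met by the constitution alone.

## Route

Step 1
Reactants: 1 divaric acid (2,4-dihydroxy-6-propylbenzoic acid)
Product: 2 benzyl 2,4-dihydroxy-6-propylbenzoate (benzyl divarate)
Conditions: BnBr (1.05 equiv), KHCO3 (1.2 equiv), DMF, 25 °C
Reagents that add atoms: benzyl bromide, BrCc1ccccc1
Why: Carboxylate O-alkylation (SN2); hydrogencarbonate ionises only the carboxylic acid and not the phenols, so the halide meets a single nucleophile, and room temperature avoids decarboxylation of the β-resorcylic acid.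

Step 2
Reactants: 2 benzyl 2,4-dihydroxy-6-propylbenzoate
Product: 3 benzyl 4-(benzyloxy)-2-hydroxy-6-propylbenzoate
Conditions: BnBr (1.05 equiv), K2CO3 (1.2 equiv), acetone, reflux
Reagents that add atoms: benzyl bromide, BrCc1ccccc1
Why: Williamson ether synthesis; O2–H is held in a hydrogen bond to the ester carbonyl, so carbonate in acetone ionises and benzylates only O4–H, and one equivalent of halide guards against a second alkylation.

Step 3
Reactants: 3 benzyl 4-(benzyloxy)-2-hydroxy-6-propylbenzoate
Product: 4 benzyl 4-(benzyloxy)-2-methoxy-6-propylbenzoate
Conditions: MeI (3 equiv), K2CO3 (3 equiv), DMF, 50 °C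
Reagents that add atoms: iodomethane, CI
Why: Williamson methylation of the remaining chelated phenol, which needs the polar solvent, an excess of the small electrophile and warmth; 3 has no other acidic site.

Step 4
Reactants: 4 benzyl 4-(benzyloxy)-2-methoxy-6-propylbenzoate
Product: 5 4-(benzyloxy)-2-methoxy-6-propylbenzoic acid
Conditions: KOH (5 equiv), DMSO–H2O 4:1, 90 °C; then 1 M HCl, 0 °C, to pH 2
Reagents that add atoms: potassium hydroxide, [K+].[OH-]
Why: Saponification (BAc2) of a di-ortho-substituted benzoate, for which poorly solvated hydroxide in aqueous DMSO is the usual remedy; both aryl ethers are inert to base, and the acid is liberated cold to avoid decarboxylation.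

Step 5
Reactants: 5 4-(benzyloxy)-2-methoxy-6-propylbenzoic acid
Product: 6 4-(benzyloxy)-2-methoxy-6-propylbenzoyl chloride
Conditions: (COCl)2 (1.2 equiv), DMF (cat.), CH2Cl2, 0 → 25 °C; evaporate, strip with toluene; crude 6 divided into two equal portions
Reagents that add atoms: oxalyl chloride, O=C(Cl)C(=O)Cl
Why: Vilsmeier-catalysed acid chloride formation, which begins at the unhindered carboxyl oxygen and so is little affected by the two ortho groups; the by-products are gases, so 6 needs no purification, and the aryl ethers are inert under these mild conditions.

Step 6
Reactants: 6 4-(benzyloxy)-2-methoxy-6-propylbenzoyl chloride (first portion)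
Product: 7 4-(benzyloxy)-2-methoxy-6-propylperoxybenzoic acid
Conditions: 30% aq. H2O2 (5 equiv), pyridine (1.1 equiv), Et2O, −10 → 0 °C, slow addition of 6 to the peroxide; cold 0.5 M HCl and water washes, MgSO4; kept as a cold Et2O solution and assayed by iodometric titration
Reagents that add atoms: hydrogen peroxide, OO
Why: Perhydrolysis of an acid chloride is the standard synthesis of aromatic peroxy acids; the excess of H2O2 and the inverse addition keep 6 scarce, so that 7 is not acylated again, and the α-effect lets H2O2 outrun water at the hindered C7. Any 8 that does form here is simply carried into step 7.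

Step 7
Reactants: 6 4-(benzyloxy)-2-methoxy-6-propylbenzoyl chloride (second portion); 7 4-(benzyloxy)-2-methoxy-6-propylperoxybenzoic acid
Product: 8 bis[4-(benzyloxy)-2-methoxy-6-propylbenzoyl] peroxide
Conditions: pyridine (1.1 equiv), Et2O, −10 → 0 °C; cold 0.5 M HCl, NaHCO3 and water washes, MgSO4; CHCl3 added and Et2O removed under reduced pressure below 10 °C, never to dryness; used at once
Reagents that add atoms: none
Why: Acylation of a peroxy acid by an acid chloride is the standard route to diacyl peroxides whose two halves are brought in separately; the peroxy oxygen is a small α-effect nucleophile that can reach the hindered acyl carbon. Both halves carry the same aroyl group, so only one peroxide can form, and the ether solvent is exchanged before warming because ethers promote induced decomposition of diacyl peroxides.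

Step 8
Reactants: 2 benzyl 2,4-dihydroxy-6-propylbenzoate (1.5 equiv); 8 bis[4-(benzyloxy)-2-methoxy-6-propylbenzoyl] peroxide
Product: 11 benzyl 3-{[4-(benzyloxy)-2-methoxy-6-propylbenzoyl]oxy}-2,4-dihydroxy-6-propylbenzoate, via aryl peroxyester 9 (not isolated), via dienone 10 (not isolated)
Conditions: CHCl3 (ethanol-free), 25 → 40 °C, dark, Ar; then aq. NaHCO3 wash (recovers 5), chromatography (recovers excess 2)
Reagents that add atoms: none
Why: This is the ortho-aroyloxylation of a phenol by a diaroyl peroxide, and the closest known case is the conversion of phenols into catechol monobenzoates with dibenzoyl peroxide. The unchelated O4'–H of 2 attacks the O–O σ* orbital of 8 in a polar, non-radical displacement that expels 5 and gives aryl peroxyester 9, whose weak O–O bond breaks in a [3,3]-sigmatropic shift over C3'=C4'–O–O–C7=O that places the former carbonyl oxygen on C3' and gives dienone 10, which enolises at once to 11. No ring is closed, and the only new stereocentre, C3' of 10, is racemic and is erased on enolisation. The step needs C3' over C5': the O2'–H···O=C chelate fixes the C1'=C2' and hence the C3'=C4' double bond (the bias that sends Claisen shifts of 4-allyloxysalicylates to C3), dienone 10 keeps that chelate whereas a C5' dienone would lose it, and C5' is also flanked by the propyl group. The step needs attack at O–O and not at C7=O: the C2 methoxy and C6 propyl groups shield the carbonyl carbon and, by twisting ring A out of conjugation, make the carboxylate a better leaving group than benzoate. The aryl ethers of ring A have no O–H and should be inert to the peroxide, and 11 is less electron-rich than 2, which is used in excess to curb a second oxidation at C5'. An acyl shift from O3' to O4' or O2' should be uphill, because O4' is the vinylogous-acid oxygen (the best leaving group) and O2' is tied up in the chelate, so 11 should also be the thermodynamic isomer. The equivalent of 5 that is released goes back into step 5.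

Step 9
Reactants: 11 benzyl 3-{[4-(benzyloxy)-2-methoxy-6-propylbenzoyl]oxy}-2,4-dihydroxy-6-propylbenzoate
Product: 12 2,4-dihydroxy-3-[(4-hydroxy-2-methoxy-6-propylbenzoyl)oxy]-6-propylbenzoic acid (target)
Conditions: H2 (1 atm), 10% Pd/C, EtOAc, 25 °C; filter, evaporate below 30 °C
Reagents that add atoms: none
Why: Hydrogenolysis of the benzyl ester and the benzyl ether over palladium is the standard neutral end game for depsides; the aprotic solvent excludes transesterification, the aryl ester, methyl ether and rings are inert, and cold evaporation avoids decarboxylation.

## Compound list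

1 | divaric acid (2,4-dihydroxy-6-propylbenzoic acid) | CCCc1cc(O)cc(O)c1C(=O)O | starting material
2 | benzyl 2,4-dihydroxy-6-propylbenzoate | CCCc1cc(O)cc(O)c1C(=O)OCc1ccccc1 | intermediate
3 | benzyl 4-(benzyloxy)-2-hydroxy-6-propylbenzoate | CCCc1cc(OCc2ccccc2)cc(O)c1C(=O)OCc1ccccc1 | intermediate
4 | benzyl 4-(benzyloxy)-2-methoxy-6-propylbenzoate | CCCc1cc(OCc2ccccc2)cc(OC)c1C(=O)OCc1ccccc1 | intermediate
5 | 4-(benzyloxy)-2-methoxy-6-propylbenzoic acid | CCCc1cc(OCc2ccccc2)cc(OC)c1C(=O)O | intermediate
6 | 4-(benzyloxy)-2-methoxy-6-propylbenzoyl chloride | CCCc1cc(OCc2ccccc2)cc(OC)c1C(=O)Cl | intermediate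
7 | 4-(benzyloxy)-2-methoxy-6-propylperoxybenzoic acid | CCCc1cc(OCc2ccccc2)cc(OC)c1C(=O)OO | intermediate
8 | bis[4-(benzyloxy)-2-methoxy-6-propylbenzoyl] peroxide | CCCc1cc(OCc2ccccc2)cc(OC)c1C(=O)OOC(=O)c1c(OC)cc(OCc2ccccc2)cc1CCC | intermediate
9 | benzyl 4-{[4-(benzyloxy)-2-methoxy-6-propylbenzoyl]peroxy}-2-hydroxy-6-propylbenzoate | CCCc1cc(OCc2ccccc2)cc(OC)c1C(=O)OOc1cc(O)c(C(=O)OCc2ccccc2)c(CCC)c1 | intermediate
10 | benzyl 3-{[4-(benzyloxy)-2-methoxy-6-propylbenzoyl]oxy}-2-hydroxy-4-oxo-6-propylcyclohexa-1,5-diene-1-carboxylate (racemic at C3', transient) | CCCc1cc(OCc2ccccc2)cc(OC)c1C(=O)OC1C(=O)C=C(CCC)C(C(=O)OCc2ccccc2)=C1O | intermediate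
11 | benzyl 3-{[4-(benzyloxy)-2-methoxy-6-propylbenzoyl]oxy}-2,4-dihydroxy-6-propylbenzoate | CCCc1cc(OCc2ccccc2)cc(OC)c1C(=O)Oc1c(O)cc(CCC)c(C(=O)OCc2ccccc2)c1O | intermediate
12 | 2,4-dihydroxy-3-[(4-hydroxy-2-methoxy-6-propylbenzoyl)oxy]-6-propylbenzoic acid | CCCc1cc(O)cc(OC)c1C(=O)Oc1c(O)cc(CCC)c(C(=O)O)c1O | target

## Step count and risk

Total step count: 9. Longest linear sequence: 9 (1 → 2 → 3 → 4 → 5 → 6 → 7 → 8 → 11 → 12). Compound 2 serves both as the precursor of ring A and as the ring-B partner. One batch of 6 supplies both halves of 8.

**Step 8 (key step).**
- *What may go wrong:*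
  - The bimolecular polar attack may be too slow, because ring B carries an ester and the peroxide is electron-rich. Homolysis or ionic carboxy-inversion of the peroxide could then outrun it.
  - Part of the [3,3] shift may go to C5', giving poor site selectivity.
  - A second oxidation of the product may occur.
- *Fallback:* install O3' first and form the acyl bond afterwards, using known chemistry. The fallback sets out from 2, uses 5, and rejoins the route at 12.
  - Rieche formylation of 2 (Cl2CHOMe, TiCl4, CH2Cl2, −10 °C) at C3' gives benzyl 3-formyl-2,4-dihydroxy-6-propylbenzoate F1.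
  - Dakin oxidation (H2O2, aq. NaOH, 0 °C) gives benzyl 2,3,4-trihydroxy-6-propylbenzoate F2.
  - The most acidic phenol, O4'–H, is benzylated (BnBr, 1 equiv K2CO3, DMF) to give benzyl 4-(benzyloxy)-2,3-dihydroxy-6-propylbenzoate F3.
  - O3'–H, the only unchelated phenol left, is esterified with 5 (TFAA, toluene) to give benzyl 4-(benzyloxy)-3-{[4-(benzyloxy)-2-methoxy-6-propylbenzoyl]oxy}-2-hydroxy-6-propylbenzoate F4.
  - Hydrogenolysis under the conditions of step 9 gives 12.

**Step 7.**
- *What may go wrong:* the O–O bond may be lost during formation, work-up or solvent exchange. The electron-rich aryl group migrates easily (carboxy-inversion), and the ortho groups speed up homolysis. The acylation may also stall at the hindered acyl chloride.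
- *Fallback:* carry the electrophilic carboxyl oxygen on iodine(III) instead of in a peroxide. The fallback sets out from 5 and rejoins the route at 11.
  - Ligand exchange of 5 (2 equiv) with PhI(OAc)2 in chlorobenzene under reduced pressure gives [bis(4-benzyloxy-2-methoxy-6-propylbenzoyloxy)iodo]benzene F5.
  - F5 is then combined with 2 (CH2Cl2, 0 °C). O4'–H binds to iodine, and the remaining carboxylate is delivered to C3' with loss of iodobenzene, which is a Wessely-type ortho-acyloxylation. Enolisation gives 11.

**Step 6.**
- *What may go wrong:* hydrolysis of the acid chloride by the water of the aqueous peroxide may compete with perhydrolysis. The peroxy acid may also lose active oxygen, or oxidise its own electron-rich ring, while it is washed and stored.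
- *Fallback:* never let the peroxy acid accumulate, and merge steps 6 and 7 into one operation. The fallback sets out from 6 and rejoins the route at 8.
  - The undivided batch of 6 (2 equiv) is added to one equivalent of sodium peroxide (aqueous acetone, 0 °C). Each peroxy acid anion is then acylated by 6 as soon as it forms, and 8 is worked up as in step 7.
  - This way makes no compound outside the compound list (entry F0).

**Step 4.**
- *What may go wrong:* hydroxide may add very slowly to the di-ortho-substituted ester. Forcing conditions invite attack on the methyl ether and decarboxylation on acidification.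
- *Fallback:* a redox detour that needs only the small hydride at C7. The fallback sets out from 4 and rejoins the route at 5.
  - LiAlH4 (THF, 0 °C) reduces 4 to [4-(benzyloxy)-2-methoxy-6-propylphenyl]methanol F6.
  - MnO2 (CH2Cl2) gives 4-(benzyloxy)-2-methoxy-6-propylbenzaldehyde F7.
  - Pinnick oxidation (NaClO2, NaH2PO4, 2-methyl-2-butene, t-BuOH–H2O) gives 5.

**Step 1.**
- *What may go wrong:* O4–H may be alkylated in competition with the carboxylate, and the electron-rich acid may slowly decarboxylate in DMF.
- *Fallback:* activate the acyl carbon instead of alkylating the carboxylate. The fallback sets out from 1 and rejoins the route at 2.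
  - Treatment of 1 with acetone, TFAA and TFA ties the carboxyl group and O2 together as 7-hydroxy-2,2-dimethyl-5-propyl-4H-1,3-benzodioxin-4-one F8.
  - Opening with benzyl alcohol and NaH (THF, 0 → 25 °C) gives 2.

## Further compounds

F1 | step 8 | benzyl 3-formyl-2,4-dihydroxy-6-propylbenzoate | CCCc1cc(O)c(C=O)c(O)c1C(=O)OCc1ccccc1
F2 | step 8 | benzyl 2,3,4-trihydroxy-6-propylbenzoate | CCCc1cc(O)c(O)c(O)c1C(=O)OCc1ccccc1
F3 | step 8 | benzyl 4-(benzyloxy)-2,3-dihydroxy-6-propylbenzoate | CCCc1cc(OCc2ccccc2)c(O)c(O)c1C(=O)OCc1ccccc1
F4 | step 8 | benzyl 4-(benzyloxy)-3-{[4-(benzyloxy)-2-methoxy-6-propylbenzoyl]oxy}-2-hydroxy-6-propylbenzoate | CCCc1cc(OCc2ccccc2)cc(OC)c1C(=O)Oc1c(O)c(C(=O)OCc2ccccc2)c(CCC)cc1OCc1ccccc1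
F5 | step 7 | [bis(4-benzyloxy-2-methoxy-6-propylbenzoyloxy)iodo]benzene | CCCc1cc(OCc2ccccc2)cc(OC)c1C(=O)OI(OC(=O)c1c(OC)cc(OCc2ccccc2)cc1CCC)c1ccccc1
F0 | step 6 | none | none
F6 | step 4 | [4-(benzyloxy)-2-methoxy-6-propylphenyl]methanol | CCCc1cc(OCc2ccccc2)cc(OC)c1CO
F7 | step 4 | 4-(benzyloxy)-2-methoxy-6-propylbenzaldehyde | CCCc1cc(OCc2ccccc2)cc(OC)c1C=O
F8 | step 1 | 7-hydroxy-2,2-dimethyl-5-propyl-4H-1,3-benzodioxin-4-one | CCCc1cc(O)cc2OC(C)(C)OC(=O)c12
A1 | alternative 1 | benzyl 2,4-bis(benzyloxy)-3-hydroxy-6-propylbenzoate | CCCc1cc(OCc2ccccc2)c(O)c(OCc2ccccc2)c1C(=O)OCc1ccccc1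
A2 | alternative 1 | benzyl 2,4-bis(benzyloxy)-3-{[4-(benzyloxy)-2-methoxy-6-propylbenzoyl]oxy}-6-propylbenzoate | CCCc1cc(OCc2ccccc2)cc(OC)c1C(=O)Oc1c(OCc2ccccc2)cc(CCC)c(C(=O)OCc2ccccc2)c1OCc1ccccc1
A3 | alternative 2 | benzyl 4-{[4-(benzyloxy)-2-methoxy-6-propylbenzoyl]oxy}-2-hydroxy-6-propylbenzoate | CCCc1cc(OCc2ccccc2)cc(OC)c1C(=O)Oc1cc(O)c(C(=O)OCc2ccccc2)c(CCC)c1
A4 | alternative 2 | benzyl 4-{[4-(benzyloxy)-2-methoxy-6-propylbenzoyl]oxy}-2,3-dihydroxy-6-propylbenzoate | CCCc1cc(OCc2ccccc2)cc(OC)c1C(=O)Oc1cc(CCC)c(C(=O)OCc2ccccc2)c(O)c1O
A5 | alternative 3 | benzyl 3-[4-(benzyloxy)-2-methoxy-6-propylbenzoyl]-2,4-dihydroxy-6-propylbenzoate | CCCc1cc(OCc2ccccc2)cc(OC)c1C(=O)c1c(O)cc(CCC)c(C(=O)OCc2ccccc2)c1O
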